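**Retrosynthetic overview**

1. The 2,2-dimethyl-2H-pyran (ring D: C4', its oxygen, CMe2, CH=CH, C5' of ring B) is disconnected last, together with the C2'–prenyl bond. This leads back to the isomeric flavan bis-ether 18 (O3'–CMe2–CH=CH2 and O4'–CMe2–C≡CH). One thermal cascade (aromatic Claisen shift, then propargyl Claisen shift / [1,5]-H shift / oxa-6π electrocyclisation) should form both C–C bonds and ring D.
2. Enabling feature: on ring B the vicinal oxygens O3' and O4' each have exactly one unsubstituted ortho carbon (C2'–H next to O3', C5'–H next to O4'). In the target these two carbons carry the prenyl CH2 and the pyran CH=, so each C–C bond is the retron of an O-to-ortho-C [3,3] shift with no regiochemical choice.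
3. Ring C (O1–C2 of the chroman) is closed before that by Mitsunobu cyclisation with inversion of an (S)-benzylic carbinol from CBS reduction. The C2–C3–C4 chain comes from a Claisen–Schmidt condensation followed by 1,4-reduction.
4. O3' and O4' are told apart at the start on 3,4-dihydroxyacetophenone (the para-acyl 4-OH reacts first). Ring order: rings A and B are bought, ring C is closed in step 8, ring D in step 9.

Key step: step 9

Assumption: the drawn stereocentre is read as (2R) (O1 > C1' > C3 > H); primed locants refer to ring B, with C1' bonded to C2 of the chroman.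

**Route**

Step 1
Reactants: 1 1-(3,4-dihydroxyphenyl)ethan-1-one; 2 3-chloro-3-methylbut-1-yne
Product: 3 1-[3-hydroxy-4-(2-methylbut-3-yn-2-yloxy)phenyl]ethan-1-one
Conditions: 2 (1.1 equiv), K2CO3 (1.1 equiv), KI (0.1 equiv), CuI (5 mol%), acetone, 50 °C, N2
Reagents that add atoms: 3-chloro-3-methylbut-1-yne (2), CC(C)(Cl)C#C
Why: Copper-catalysed propargylic O-alkylation (a Williamson-type etherification of a tertiary propargylic chloride) should occur at the 4-OH only, because one equivalent of carbonate forms the more acidic para-acyl phenoxide while the 3-OH stays protonated and hydrogen-bonded.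

Step 2
Reactants: 4 2-methylbut-3-en-2-ol; 5 di-tert-butyl dicarbonate
Product: 7 tert-butyl 2-methylbut-3-en-2-yl carbonate, via lithium 2-methylbut-3-en-2-olate 6 (not isolated)
Conditions: n-BuLi (1.05 equiv), THF, −78 → 0 °C; then 5, 0 °C → rt
Reagents that add atoms: di-tert-butyl dicarbonate (5), CC(C)(C)OC(=O)OC(=O)OC(C)(C)C
Why: O-acylation of the tertiary lithium alkoxide by the dicarbonate (carbonate formation) should give the allylic carbonate that serves as the π-allyl precursor in step 3.

Step 3
Reactants: 3 1-[3-hydroxy-4-(2-methylbut-3-yn-2-yloxy)phenyl]ethan-1-one; 7 tert-butyl 2-methylbut-3-en-2-yl carbonate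
Product: 8 1-[3-(2-methylbut-3-en-2-yloxy)-4-(2-methylbut-3-yn-2-yloxy)phenyl]ethan-1-one
Conditions: 7 (1.5 equiv), Pd(PPh3)4 (5 mol%), THF, 0 °C
Reagents that add atoms: tert-butyl 2-methylbut-3-en-2-yl carbonate (7), C=CC(C)(C)OC(=O)OC(C)(C)C
Why: In this Tsuji–Trost decarboxylative O-allylation, zerovalent palladium ionises the carbonate, the released tert-butoxide deprotonates the phenol, and the phenoxide should attack the more substituted terminus of the 1,1-dimethyl-π-allylpalladium complex under kinetic control at 0 °C (the established reverse prenylation of phenols), the terminal alkyne and aryl propargyl ether being inert at this temperature.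

Step 4
Reactants: 9 2,4-dihydroxybenzaldehyde; 10 chloromethyl methyl ether
Product: 11 2-hydroxy-4-(methoxymethoxy)benzaldehyde
Conditions: 10 (1.05 equiv), K2CO3 (1.1 equiv), acetone, 0 °C → rt
Reagents that add atoms: chloromethyl methyl ether (10), COCCl
Why: Williamson O-alkylation should be selective for the 4-OH because the 2-OH is held in a hydrogen bond to the formyl group and is far less nucleophilic.

Step 5
Reactants: 8 1-[3-(2-methylbut-3-en-2-yloxy)-4-(2-methylbut-3-yn-2-yloxy)phenyl]ethan-1-one; 11 2-hydroxy-4-(methoxymethoxy)benzaldehyde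
Product: 13 (2E)-3-[2-hydroxy-4-(methoxymethoxy)phenyl]-1-[3-(2-methylbut-3-en-2-yloxy)-4-(2-methylbut-3-yn-2-yloxy)phenyl]prop-2-en-1-one, via aldol adduct 12 (not isolated)
Conditions: KOH (4 equiv, base catalyst), EtOH, rt, 24–48 h; aq. NH4Cl to pH 7
Reagents that add atoms: none
Why: Claisen–Schmidt (crossed aldol) condensation of the methyl ketone enolate with the non-enolisable aldehyde, followed by E1cB dehydration of 12, should give the (E)-enone, all ether groups being stable to hydroxide and the neutral quench avoiding flavylium formation.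

Step 6
Reactants: 13 (2E)-3-[2-hydroxy-4-(methoxymethoxy)phenyl]-1-[3-(2-methylbut-3-en-2-yloxy)-4-(2-methylbut-3-yn-2-yloxy)phenyl]prop-2-en-1-one
Product: 15 3-[2-hydroxy-4-(methoxymethoxy)phenyl]-1-[3-(2-methylbut-3-en-2-yloxy)-4-(2-methylbut-3-yn-2-yloxy)phenyl]propan-1-one, via boron enolate 14 (not isolated)
Conditions: catecholborane (3 equiv), THF, 0 °C → rt; then MeOH, pH 7 buffer
Reagents that add atoms: none
Why: Conjugate reduction of an acyclic enone by catecholborane (1,4-hydroboration through a six-membered transition state of the s-cis conformer) should give boron enolate 14, protonated on work-up, while uncatalysed catecholborane does not hydroborate the isolated terminal alkene or alkyne at room temperature and the enolate keeps the carbonyl group from 1,2-reduction.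

Step 7
Reactants: 15 3-[2-hydroxy-4-(methoxymethoxy)phenyl]-1-[3-(2-methylbut-3-en-2-yloxy)-4-(2-methylbut-3-yn-2-yloxy)phenyl]propan-1-one
Product: 17 2-[(3S)-3-hydroxy-3-[3-(2-methylbut-3-en-2-yloxy)-4-(2-methylbut-3-yn-2-yloxy)phenyl]propyl]-5-(methoxymethoxy)phenol, via bis-catecholborate ester 16 (not isolated)
Conditions: (R)-1-methyl-3,3-diphenyl-tetrahydro-1H,3H-pyrrolo[1,2-c][1,3,2]oxazaborole [(R)-Me-CBS, 20 mol%], catecholborane (2.5 equiv), toluene, −78 °C; then MeOH, aq. work-up
Reagents that add atoms: none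
Why: In this Corey–Bakshi–Shibata reduction, with the aryl group as the large and the CH2CH2Ar chain as the small substituent, the (R)-oxazaborolidine should deliver hydride to the face that gives the (S)-carbinol (mirror image of the (S)-catalyst/(R)-1-arylalkanol rule), and catecholborane at −78 °C leaves the alkene and alkyne untouched.

Step 8
Reactants: 17 2-[(3S)-3-hydroxy-3-[3-(2-methylbut-3-en-2-yloxy)-4-(2-methylbut-3-yn-2-yloxy)phenyl]propyl]-5-(methoxymethoxy)phenol
Product: 18 (2R)-7-(methoxymethoxy)-2-[3-(2-methylbut-3-en-2-yloxy)-4-(2-methylbut-3-yn-2-yloxy)phenyl]-3,4-dihydro-2H-chromene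
Conditions: PPh3 (1.5 equiv), DIAD (1.5 equiv), THF (0.02 M), 0 °C → rt
Reagents that add atoms: none
Why: Intramolecular Mitsunobu etherification (6-exo-tet SN2 displacement of the oxyphosphonium group by the phenoxide) should close ring C with inversion, turning the (S)-carbinol into the (2R)-chroman, the two bulky tertiary alkoxy groups on ring B being twisted out of conjugation and so disfavouring an SN1 leak.

Step 9
Reactants: 18 (2R)-7-(methoxymethoxy)-2-[3-(2-methylbut-3-en-2-yloxy)-4-(2-methylbut-3-yn-2-yloxy)phenyl]-3,4-dihydro-2H-chromene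
Product: 22 6-[(2R)-7-(methoxymethoxy)-3,4-dihydro-2H-chromen-2-yl]-2,2-dimethyl-7-(3-methylbut-2-en-1-yl)-2H-chromen-8-ol, via prenyl phenol 19 (not isolated), via allenyl catechol 20 (not isolated), via ortho-quinone methide 21 (not isolated)
Conditions: N,N-diethylaniline (0.05 M, degassed), 165 °C, argon
Reagents that add atoms: none
Why: Heating should first trigger the aromatic Claisen [3,3] shift of the O3' 1,1-dimethylallyl ether to C2', its only unsubstituted ortho carbon, and rearomatisation gives prenyl phenol 19; the O4' 1,1-dimethylpropargyl ether then undergoes the propargyl Claisen [3,3] shift to C5', again the only free ortho carbon, and enolisation gives allenyl catechol 20. A [1,5]-hydrogen shift from the O4' hydroxyl to the central allene carbon produces ortho-quinone methide 21, and its thermal disrotatory oxa-6π electrocyclisation (O4' onto the CMe2 terminus, six-membered, the only ring formed) closes ring D. The closest known reaction types are the thermal conversion of aryl 1,1-dimethylpropargyl ethers into 2,2-dimethyl-2H-chromenes and the Claisen rearrangement of aryl 1,1-dimethylallyl ethers into ortho-prenylphenols, here run in one flask on one arene. No stereocentre is formed, and the (2R) centre is a spectator, since the medium is neutral to weakly basic and O4' is a free hydroxyl only in the short-lived intermediates 20 and 21. The selectivity needed is regiochemical (C2' and not C6' for the prenyl group, C5' for the pyran carbon, chromene and not benzofuran); it is secured by the 3',4'-dioxygenation pattern, which leaves each ether oxygen one blocked and one free ortho position so that only the dienones formed at C2' and C5' can tautomerise irreversibly, and by the gem-dimethyl group, which steers the allene into the [1,5]-H shift/electrocyclisation channel.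

Step 10
Reactants: 22 6-[(2R)-7-(methoxymethoxy)-3,4-dihydro-2H-chromen-2-yl]-2,2-dimethyl-7-(3-methylbut-2-en-1-yl)-2H-chromen-8-ol
Product: 23 6-[(2R)-7-hydroxy-3,4-dihydro-2H-chromen-2-yl]-2,2-dimethyl-7-(3-methylbut-2-en-1-yl)-2H-chromen-8-ol
Conditions: HCl (1.25 M in MeOH, cat.), MeOH/THF, rt
Reagents that add atoms: none
Why: Acid-catalysed transacetalisation of the aryl methoxymethyl ether with methanol should free the C7 phenol under conditions mild enough (dilute acid, room temperature) to leave the prenyl group, the chromene double bond, the benzylic C2–O1 bond and hence the (2R) centre untouched.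

**Compound list**

1 | 1-(3,4-dihydroxyphenyl)ethan-1-one | CC(=O)c1ccc(O)c(O)c1 | starting material
2 | 3-chloro-3-methylbut-1-yne | CC(C)(Cl)C#C | starting material
3 | 1-[3-hydroxy-4-(2-methylbut-3-yn-2-yloxy)phenyl]ethan-1-one | CC(=O)c1ccc(OC(C)(C)C#C)c(O)c1 | intermediate
4 | 2-methylbut-3-en-2-ol | CC(C)(O)C=C | starting material
5 | di-tert-butyl dicarbonate | CC(C)(C)OC(=O)OC(=O)OC(C)(C)C | starting material
6 | lithium 2-methylbut-3-en-2-olate (not isolated) | [Li+].[O-]C(C)(C)C=C | intermediate
7 | tert-butyl 2-methylbut-3-en-2-yl carbonate | C=CC(C)(C)OC(=O)OC(C)(C)C | intermediate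
8 | 1-[3-(2-methylbut-3-en-2-yloxy)-4-(2-methylbut-3-yn-2-yloxy)phenyl]ethan-1-one | CC(=O)c1ccc(OC(C)(C)C#C)c(OC(C)(C)C=C)c1 | intermediate
9 | 2,4-dihydroxybenzaldehyde | O=Cc1ccc(O)cc1O | starting material
10 | chloromethyl methyl ether | COCCl | starting material
11 | 2-hydroxy-4-(methoxymethoxy)benzaldehyde | O=Cc1ccc(OCOC)cc1O | intermediate
12 | aldol adduct (racemic, not isolated): 3-hydroxy-3-[2-hydroxy-4-(methoxymethoxy)phenyl]-1-[3-(2-methylbut-3-en-2-yloxy)-4-(2-methylbut-3-yn-2-yloxy)phenyl]propan-1-one | O=C(CC(O)c1ccc(OCOC)cc1O)c1ccc(OC(C)(C)C#C)c(OC(C)(C)C=C)c1 | intermediate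
13 | (2E)-3-[2-hydroxy-4-(methoxymethoxy)phenyl]-1-[3-(2-methylbut-3-en-2-yloxy)-4-(2-methylbut-3-yn-2-yloxy)phenyl]prop-2-en-1-one | O=C(/C=C/c1ccc(OCOC)cc1O)c1ccc(OC(C)(C)C#C)c(OC(C)(C)C=C)c1 | intermediate
14 | boron enolate (not isolated): (Z)-catecholboron enolate of 15, the phenol also carried as its catecholborate | C=CC(C)(C)Oc1cc(ccc1OC(C)(C)C#C)/C(OB1Oc2ccccc2O1)=C/Cc1ccc(OCOC)cc1OB1Oc2ccccc2O1 | intermediate
15 | 3-[2-hydroxy-4-(methoxymethoxy)phenyl]-1-[3-(2-methylbut-3-en-2-yloxy)-4-(2-methylbut-3-yn-2-yloxy)phenyl]propan-1-one | O=C(CCc1ccc(OCOC)cc1O)c1ccc(OC(C)(C)C#C)c(OC(C)(C)C=C)c1 | intermediate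
16 | bis-catecholborate ester of 17 (not isolated), (S) at the carbinol carbon | O1c2ccccc2OB1O[C@@H](CCc1ccc(OCOC)cc1OB1Oc2ccccc2O1)c1ccc(OC(C)(C)C#C)c(OC(C)(C)C=C)c1 | intermediate
17 | 2-[(3S)-3-hydroxy-3-[3-(2-methylbut-3-en-2-yloxy)-4-(2-methylbut-3-yn-2-yloxy)phenyl]propyl]-5-(methoxymethoxy)phenol | O[C@@H](CCc1ccc(OCOC)cc1O)c1ccc(OC(C)(C)C#C)c(OC(C)(C)C=C)c1 | intermediate
18 | (2R)-7-(methoxymethoxy)-2-[3-(2-methylbut-3-en-2-yloxy)-4-(2-methylbut-3-yn-2-yloxy)phenyl]-3,4-dihydro-2H-chromene | C=CC(C)(C)Oc1cc([C@H]2CCc3ccc(OCOC)cc3O2)ccc1OC(C)(C)C#C | intermediate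
19 | prenyl phenol (not isolated): 3-[(2R)-7-(methoxymethoxy)-3,4-dihydro-2H-chromen-2-yl]-2-(3-methylbut-2-en-1-yl)-6-(2-methylbut-3-yn-2-yloxy)phenol | CC(C)=CCc1c(O)c(OC(C)(C)C#C)ccc1[C@H]2CCc3ccc(OCOC)cc3O2 | intermediate
20 | allenyl catechol (not isolated): 4-[(2R)-7-(methoxymethoxy)-3,4-dihydro-2H-chromen-2-yl]-6-(3-methylbuta-1,2-dien-1-yl)-3-(3-methylbut-2-en-1-yl)benzene-1,2-diol | CC(C)=CCc1c(O)c(O)c(C=C=C(C)C)cc1[C@H]2CCc3ccc(OCOC)cc3O2 | intermediate
21 | ortho-quinone methide (not isolated): (6Z)-2-hydroxy-4-[(2R)-7-(methoxymethoxy)-3,4-dihydro-2H-chromen-2-yl]-6-(3-methylbut-2-en-1-ylidene)-3-(3-methylbut-2-en-1-yl)cyclohexa-2,4-dien-1-one | O=C1/C(=C\C=C(C)C)C=C([C@H]2CCc3ccc(OCOC)cc3O2)C(CC=C(C)C)=C1O | intermediate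
22 | 6-[(2R)-7-(methoxymethoxy)-3,4-dihydro-2H-chromen-2-yl]-2,2-dimethyl-7-(3-methylbut-2-en-1-yl)-2H-chromen-8-ol | CC(C)=CCc1c([C@H]2CCc3ccc(OCOC)cc3O2)cc2c(c1O)OC(C)(C)C=C2 | intermediate
23 | 6-[(2R)-7-hydroxy-3,4-dihydro-2H-chromen-2-yl]-2,2-dimethyl-7-(3-methylbut-2-en-1-yl)-2H-chromen-8-ol | CC(C)=CCc1c([C@H]2CCc3ccc(O)cc3O2)cc2c(c1O)OC(C)(C)C=C2 | target

**Summary**

Total steps: 10. Longest linear sequence: 8 steps (1, 3, 5, 6, 7, 8, 9, 10).

Steps most likely to fail:

1. Step 9. The tertiary allyl ether may fragment (loss of isoprene) or migrate by the ipso/para path before the ortho shift, and the two rearrangements may not mesh at one temperature, so that the first-formed prenyl phenol degrades while the propargyl ether is still unreacted. Fallback: decouple the two events and close ring D by metal catalysis instead of the pericyclic sequence. It sets out from 18: Ph3PAuNTf2 (2 mol%, a cationic monovalent gold catalyst), CH2Cl2, rt should effect 6-endo-dig hydroarylation of the aryl propargyl ether at C5' and give (2R)-2-[2,2-dimethyl-8-(2-methylbut-3-en-2-yloxy)-2H-chromen-6-yl]-7-(methoxymethoxy)-3,4-dihydro-2H-chromene F1. Heating F1 in toluene at 110–120 °C (sealed tube) should then complete the aromatic Claisen shift to C2' alone, and the route is rejoined at 22.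

2. Step 6. Hydride delivery may not be chemoselective: hydroboration of the terminal alkene or alkyne, or 1,2-reduction, could compete with a slow 1,4-addition to an electron-rich enone. Fallback: saturate the C=C bond by catalytic hydrogenation before the unsaturated ethers exist. It sets out from 1 and 11 and comes back at 15.
   - 1 is dibenzylated (BnBr, K2CO3, DMF) to 1-[3,4-bis(benzyloxy)phenyl]ethan-1-one F2.
   - 11 is capped at its 2-OH (SEMCl, i-Pr2NEt, CH2Cl2) to give 4-(methoxymethoxy)-2-{[2-(trimethylsilyl)ethoxy]methoxy}benzaldehyde F3.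
   - Claisen–Schmidt condensation of F2 with F3 (KOH, EtOH) gives the fully protected chalcone F4.
   - H2, 10% Pd/C, EtOAc saturates the alkene and removes both benzyl groups to give the catechol ketone F5.
   - The para-acyl 4-OH of F5 is propargylated with 2 as in step 1 to give the mono-propargyl ether F6.
   - The 3-OH of F6 is reverse-prenylated with 7 as in step 3 to give the bis-ether F7.
   - Bu4NF (THF, 50 °C) removes the silylethoxymethyl group and returns 15.

3. Step 10. Acid may cause side reactions during acetal cleavage: addition of the C8 hydroxyl to the prenyl double bond, addition to the chromene, or ionisation of the benzylic C2–O1 bond with loss of configuration. Fallback: exchange the acetal for a silyl group without Brønsted acid. It sets out from 22: Et3SiOTf (3 equiv), 2,2'-bipyridyl (4 equiv), CH2Cl2, 0 °C → rt should convert the aryl methoxymethyl ether (and the free phenol) into the bis(triethylsilyl) ether F8, and Bu4NF/AcOH (THF, 0 °C) then returns 23.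

**Further compounds**

F1 | step 9 | (2R)-2-[2,2-dimethyl-8-(2-methylbut-3-en-2-yloxy)-2H-chromen-6-yl]-7-(methoxymethoxy)-3,4-dihydro-2H-chromene | C=CC(C)(C)Oc1cc([C@H]2CCc3ccc(OCOC)cc3O2)cc2C=CC(C)(C)Oc12
F2 | step 6 | 1-[3,4-bis(benzyloxy)phenyl]ethan-1-one | CC(=O)c1ccc(OCc2ccccc2)c(OCc2ccccc2)c1
F3 | step 6 | 4-(methoxymethoxy)-2-{[2-(trimethylsilyl)ethoxy]methoxy}benzaldehyde | O=Cc1ccc(OCOC)cc1OCOCC[Si](C)(C)C
F4 | step 6 | (2E)-1-[3,4-bis(benzyloxy)phenyl]-3-[4-(methoxymethoxy)-2-{[2-(trimethylsilyl)ethoxy]methoxy}phenyl]prop-2-en-1-one | O=C(/C=C/c1ccc(OCOC)cc1OCOCC[Si](C)(C)C)c1ccc(OCc2ccccc2)c(OCc2ccccc2)c1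
F5 | step 6 | 1-(3,4-dihydroxyphenyl)-3-[4-(methoxymethoxy)-2-{[2-(trimethylsilyl)ethoxy]methoxy}phenyl]propan-1-one | O=C(CCc1ccc(OCOC)cc1OCOCC[Si](C)(C)C)c1ccc(O)c(O)c1
F6 | step 6 | 1-[3-hydroxy-4-(2-methylbut-3-yn-2-yloxy)phenyl]-3-[4-(methoxymethoxy)-2-{[2-(trimethylsilyl)ethoxy]methoxy}phenyl]propan-1-one | O=C(CCc1ccc(OCOC)cc1OCOCC[Si](C)(C)C)c1ccc(OC(C)(C)C#C)c(O)c1
F7 | step 6 | 1-[3-(2-methylbut-3-en-2-yloxy)-4-(2-methylbut-3-yn-2-yloxy)phenyl]-3-[4-(methoxymethoxy)-2-{[2-(trimethylsilyl)ethoxy]methoxy}phenyl]propan-1-one | O=C(CCc1ccc(OCOC)cc1OCOCC[Si](C)(C)C)c1ccc(OC(C)(C)C#C)c(OC(C)(C)C=C)c1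
F8 | step 10 | triethyl({2,2-dimethyl-7-(3-methylbut-2-en-1-yl)-6-[(2R)-7-(triethylsilyloxy)-3,4-dihydro-2H-chromen-2-yl]-2H-chromen-8-yl}oxy)silane | CC(C)=CCc1c([C@H]2CCc3ccc(O[Si](CC)(CC)CC)cc3O2)cc2c(c1O[Si](CC)(CC)CC)OC(C)(C)C=C2
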